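Numbering used throughout: ring carbons C1–C10 (C1 and C3 carbinols, C2 methylene, C4 and C10 methyl-bearing olefin carbons, C6 lactone carbinol, C7 ring fusion, C8 angelate carbinol); C11, C12 and C13 are the lactone α-carbon, carbonyl and exocyclic methylene. In this numbering target 30 is (1S,3S,6S,7S,8R; 4Z,9Z).

## The problem

Target 30 is a cyclodeca-4,9-diene carrying an α-methylene-γ-butyrolactone that is cis-fused across C6–C7. A ten-membered carbocycle with two Z-trisubstituted olefins is hard to close directly: medium-ring closure is slow, and Z-trisubstituted geometry is difficult to secure in an open chain. Five stereocentres have to be set. C6, C7 and C8 form a contiguous all-cis triad, while C1 and C3 form an anti-1,3-diol separated from that triad by the two olefins. C7 can be bought (carvone) and can direct its neighbours C6 and C8; C1 can direct C3 by hydroxyl-delivered hydride; linking C1 to C7, however, needs a rigid relay. The α-methylene lactone (a Michael acceptor), the angelate (prone to Z→E isomerisation and acyl migration) and the two allylic alcohols on a flexible diene ring (acid-triggered transannular reactions) will not survive rough treatment and must appear late. The enabling feature is that C3 and C8 are both oxygenated and sit 1,6 across the ring. An imaginary C3–C8 bond turns the ring into a cis-fused octalin made of ring A (C3–C2–C1–C10=C9–C8) and ring B (C3–C4=C5–C6–C7–C8). Ring B is the carvone skeleton, both olefins become endocyclic in six-membered rings (necessarily Z), and cleaving the ring-fusion glycol puts carbonyls exactly on C3 and C8.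

## Retrosynthesis

**Lactone and last protecting groups (30 ⇒ 29 ⇒ 26).** The C12–O6 acyl bond is cut and C12 is lowered to the alcohol level, so the Michael acceptor is never carried through earlier steps. Diol 26, a 2-methylene-1,4-diol, is far more robust than the lactone. The forward step must oxidise the primary allylic alcohol in preference to everything else; the C1/C3 silyl ethers of 29 are then removed by fluoride, so the last step is not acidic.

**Angelate and C8 carbinol (25 ⇒ 22 + 23; 22 ⇒ 21).** The C8–O acyl bond is cut to alcohol 22 and angelic acid 23, and the C8–H bond is cut to ketone 21. Acylating before the lactone exists avoids exposing the methylene lactone to acylation conditions. The forward steps must avoid Z→E isomerisation of the ester and must deliver hydride to the correct face of the C8 enone next to C7.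

**C3 carbinol (21 ⇒ 20 ⇒ 19).** The C3–H bond is cut to β-hydroxy ketone 19. Of the two enones in 19, only C3 has a β-hydroxyl (at C1), so a hydroxyl-delivered hydride both selects C3 over C8 and sets the 1,3-anti relationship. Diol 20 is then silylated to 21.

**Ring expansion (19 ⇒ 18), the key cut.** The C3–C8 bond is formed in the retrosynthetic direction, giving cis-fused octalin triol 18. Against cuts at C1–C2, C3–C4 or C5–C6 (the three roads below), this one removes the medium ring and both Z-olefin problems at once and leaves only six-membered-ring chemistry. The forward reaction has to cleave a cis ditertiary glycol without touching the C1 alcohol or the enolisable C7 centre.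

**Ring A (18 ⇒ 16 ⇒ 14 ⇒ 13 ⇒ 10 + 11).** Four bonds are cut in turn:
- C1–H: enone 16 is reduced under delivery from the C3 hydroxyl.
- C9=C10: the olefin comes from selenide 14.
- C2–C3: an intramolecular aldol of diketone 13, which forces cis ring fusion.
- C8–C9: Michael addition of the enolate of 10 to 3-methylbut-3-en-2-one 11.

The variant that attaches an alkenyl group at C8 and closes ring A by metathesis (compounds F4–F7 below) makes the C2–C3 bond intermolecularly. The facial outcome at C3 is then uncertain and would propagate to C1, so it is kept as a fallback only.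

**C8 oxygen (10 ⇒ 9 ⇒ 8).** The C8–O bond is cut to enone 8. Oxygen is introduced before carbon so that the later C–C bond formation, anti to the C7 side chain, puts C9 trans and the oxygen cis to that chain. This is the arrangement that lets the aldol close a cis-fused ring.

**C6 and C12 oxygens (8 ⇒ 7 ⇒ 6 ⇒ 5 ⇒ 4 ⇒ 3 ⇒ 1).** The C6–O bond is traced to a vinylogous enolate oxidation of (S)-carvone 1 followed by inversion (3 → 4). The C12–O bond is traced to ene-type chlorination of the isopropenyl group and acetate displacement (5, 6). Methanolysis to diol 7 and double silylation give 8. C7 is the stereocentre of 1 and is never touched.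

## Roads not taken

**Alternative 1:** cut C1–C2 (with C3–O) by an intramolecular nitrile oxide cycloaddition. NaOCl would convert open-chain aldoxime A2 into a nitrile oxide that adds across its terminal C2=C3 olefin to give isoxazoline-bridged macrocycle A1.
- Merits: the C1 carbonyl and C3 oxygen appear in one step as a masked aldol, and the route is more convergent than the chosen one.
- Weak points: ten-membered closure by dipolar cycloaddition competes with nitrile oxide dimerisation. The new C3 centre has no adjacent stereocentre to guide it. Both Z-trisubstituted olefins of A2 must be made in an open chain. A1 carries a lactone without its methylene, so a late α-methylenation next to free hydroxyls is still needed, as is N–O cleavage beside two olefins.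
- Comparison: the chosen plan is longer and linear, but it makes both olefins inside six-membered rings and never closes a medium ring.

**Alternative 2:** cut C5–C6 by coupling the thioester and (Z)-alkenylstannane termini of A4 with Pd2(dba)3 (zerovalent palladium) and copper thiophene-2-carboxylate (monovalent copper), closing cyclodecadienone A3.
- Merits: neutral, highly tolerant conditions, and two fragments of similar size. In convergence this road is better than the chosen one.
- Weak points: it is again a ten-membered closure at high dilution. A4 needs a geometrically pure Z-stannane beside the C3 stereocentre and a second Z-olefin made acyclically. In A3, C7 lies α to the new ketone with the C8 ether β to it, so epimerisation and elimination threaten. All four carbinol centres of A4 must come from asymmetric synthesis, not from a purchased ring. Reduction at C6, lactonisation, methylenation and angeloylation still follow.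
- Comparison: the chosen plan takes C7 from carvone and relays it through rigid rings to C6, C8 and C1.

**Alternative 3:** cut C3–C4 by a CrCl2 (divalent chromium)/NiCl2 (divalent nickel) alkenylchromium addition of seco iodo-aldehyde A6, giving the C1 silyl ether of the target, A5.
- Merits: it closes the ring on the fully functionalised skeleton, needs no redox correction afterwards and leaves one deprotection. In end-game economy it beats the chosen plan.
- Weak points: the C3 configuration is created during a medium-ring closure with no reliable model. The Z-alkenyl iodide of A6 must be built next to the lactone carbinol. The methylene lactone, the angelate and a β-silyloxy aldehyde must all be carried through fragment assembly.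
- Comparison: the chosen plan pays with two ketones that must be reduced again, but C3 is set by hydroxyl delivery from C1, and no sensitive group is present before the last three steps.

Key step: step 13

## Route

Assumption: the peracid attacks C6 of dienol ether 2 on the face opposite the C7 isopropenyl group (trans alcohol 3), as is usual for attack next to a ring substituent; the inversion in step 2 rests on this.

Step 1
Reactants: 1 (S)-carvone
Product: 3 trans-γ-hydroxycarvone [(4R,5S)-4-hydroxy-2-methyl-5-(prop-1-en-2-yl)cyclohex-2-en-1-one; C6–OH trans to the C7 isopropenyl group], via extended trimethylsilyl dienol ether 2 (not isolated)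
Conditions: KH, THF, 0 °C → rt; Me3SiCl, −78 °C; solvent switch; mCPBA, CH2Cl2, −20 °C; aq. NaHCO3, then citric acid/MeOH work-up
Reagents that add atoms: meta-chloroperoxybenzoic acid (mCPBA), OOC(=O)c1cccc(Cl)c1
Why: Vinylogous Rubottom oxidation: the equilibrated potassium dienolate is silylated on oxygen, and the peracid attacks the terminal (γ) carbon C6 of the 1-silyloxydiene, as in the 6-hydroxylation of steroidal dienol ethers. Attack anti to the C7 substituent gives the trans alcohol; the electron-poor course via the dienol ether leaves the isopropenyl group untouched at low temperature.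

Step 2
Reactants: 3 trans-γ-hydroxycarvone
Product: 4 cis-γ-(4-nitrobenzoyloxy)carvone [(1S,6S)-3-methyl-4-oxo-6-(prop-1-en-2-yl)cyclohex-2-en-1-yl 4-nitrobenzoate]
Conditions: 4-O2NC6H4CO2H, PPh3, DIAD, THF, 0 °C → rt
Reagents that add atoms: 4-nitrobenzoic acid, O=C(O)c1ccc(cc1)[N+](=O)[O-]
Why: Mitsunobu esterification with the acidic 4-nitrobenzoic acid proceeds by SN2 displacement of the alkoxyphosphonium ion and inverts C6, placing the oxygen cis to the C7 side chain as the cis-lactone requires.

Step 3
Reactants: 4 cis-γ-(4-nitrobenzoyloxy)carvone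
Product: 5 (1S,6S)-6-(3-chloroprop-1-en-2-yl)-3-methyl-4-oxocyclohex-2-en-1-yl 4-nitrobenzoate
Conditions: Ca(OCl)2, CO2 (dry ice), CH2Cl2/H2O, 0 °C
Reagents that add atoms: calcium hypochlorite, [Ca+2].[O-]Cl.[O-]Cl
Why: Hypochlorous acid generated in situ chlorinates the electron-rich 1,1-disubstituted olefin in an ene-type process with double-bond shift (the known route to 10-chlorocarvone); the enone olefin and the electron-poor ester are inert.

Step 4
Reactants: 5 allylic chloride
Product: 6 (1S,6S)-6-(3-acetoxyprop-1-en-2-yl)-3-methyl-4-oxocyclohex-2-en-1-yl 4-nitrobenzoate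
Conditions: KOAc, n-Bu4NI (cat.), DMF, 50 °C
Reagents that add atoms: potassium acetate, CC(=O)[O-].[K+]
Why: SN2 displacement of a primary allylic chloride by acetate under iodide catalysis; acetate is too weak a base to eliminate the γ-acyloxy group.

Step 5
Reactants: 6 diester
Product: 7 (4S,5S)-4-hydroxy-5-(3-hydroxyprop-1-en-2-yl)-2-methylcyclohex-2-en-1-one (cis diol)
Conditions: K2CO3 (cat.), MeOH, 0 °C
Reagents that add atoms: none
Why: Zemplén-type transesterification removes both esters; the activated 4-nitrobenzoate and the primary acetate cleave at 0 °C before the γ-position of the enone can epimerise.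

Step 6
Reactants: 7 cis diol
Product: 8 (4S,5S)-2-methyl-4-(triethylsilyloxy)-5-[3-(triethylsilyloxy)prop-1-en-2-yl]cyclohex-2-en-1-one
Conditions: Et3SiCl, imidazole, DMF, 0 °C → rt
Reagents that add atoms: chlorotriethylsilane, CC[Si](Cl)(CC)CC
Why: Standard silylation of a primary and a secondary allylic alcohol; triethylsilyl is chosen so that it can later be removed in the presence of tert-butyldimethylsilyl ethers.

Step 7
Reactants: 8 bis(triethylsilyl) enone
Product: 9 α′-hydroxy ketone: 8 with a hydroxyl on C8 (the CH2 next to the carbonyl), trans to the C7 side chain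
Conditions: KN(SiMe3)2, THF, −78 °C; 2-(benzenesulfonyl)-3-phenyloxaziridine, −78 °C; AcOH quench
Reagents that add atoms: 2-(benzenesulfonyl)-3-phenyloxaziridine, O=S(=O)(c1ccccc1)N1OC1c1ccccc1
Why: Kinetic deprotonation gives the cross-conjugated α′-enolate, which is hydroxylated by the Davis oxaziridine anti to the C7 side chain. The C8 configuration formed here is erased in step 9.

Step 8
Reactants: 9 α′-hydroxy ketone
Product: 10 2-methoxypropan-2-yl ether of 9 (C8–O–C(CH3)2OCH3)
Conditions: 2-methoxypropene, PPTS (cat.), CH2Cl2, 0 °C
Reagents that add atoms: 2-methoxypropene, COC(C)=C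
Why: Acid-catalysed addition of the alcohol to the enol ether gives a mixed acetal. Unlike a silyl group it cannot migrate to the enolate oxygen in step 9, and it is cleaved by aqueous acetic acid in step 12.

Step 9
Reactants: 10 protected α′-hydroxy ketone; 11 3-methylbut-3-en-2-one
Product: 13 1,5-diketone: C8 now quaternary with the acetal oxygen cis and the new chain C9H2–C10(CH3)(SePh)–C1(=O)–C2H3 trans to the C7 side chain (C10 epimers), via lithium enolate of the Michael adduct 12 (not isolated)
Conditions: LiN(i-Pr)2, THF, −78 °C; 11 (slow addition), −78 °C; PhSeCl, −78 °C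
Reagents that add atoms: benzeneselenenyl chloride, Cl[Se]c1ccccc1
Why: First stage of a Robinson-type annulation: the α-alkoxy lithium enolate adds 1,4 to the vinyl ketone from the face opposite the C7 side chain and the C6 silyloxy group, fixing C8. The regiodefined product enolate is trapped at C10 by α-selenenylation, which also leaves the methyl group as the only enolisable position of the new ketone.

Step 10
Reactants: 13 selenenylated 1,5-diketone
Product: 14 cis-fused bicyclic ketol: ring A closed by the C2–C3 bond, tertiary C3–OH cis to the C8 acetal oxygen, C1 ketone, C10 bearing CH3 and SePh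
Conditions: LiN(SiMe3)2, THF, −78 → −40 °C; AcOH, −78 °C
Reagents that add atoms: none
Why: Intramolecular aldol addition of the methyl ketone enolate to the C3 carbonyl (six-membered ring, Robinson ketol stage). The tether from C8 delivers C2 to the face that carries C9, so the ring fusion and the two ring-fusion oxygens are cis; the cold acidic quench prevents dehydration.

Step 11
Reactants: 14 seleno ketol
Product: 16 cis-fused octalenone: C9=C10(CH3)–C1(=O) enone in ring A, C3–OH free, C8 acetal retained, via selenoxide 15 (not isolated)
Conditions: H2O2 (30 % aq.), pyridine, CH2Cl2, 0 °C → rt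
Reagents that add atoms: none
Why: Selenide oxidation and selenoxide syn-elimination at or below room temperature give the conjugated endocyclic enone under conditions that do not dehydrate the β-hydroxy ketone. The olefin is Z by virtue of the six-membered ring.

Step 12
Reactants: 16 octalenone
Product: 18 cis-fused octalin triol: OH at C1, C3 and C8; C3–OH and C8–OH cis to each other and to the C6 silyloxy and C7 side chain; C1–OH on the opposite face, via methoxypropyl ether of the triol 17 (not isolated)
Conditions: Me4NBH(OAc)3, MeCN/AcOH, −30 °C; then H2O, 0 °C → rt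
Reagents that add atoms: none
Why: Hydroxyl-directed (Evans–Saksena-type) reduction: the C3 hydroxyl, axial on ring A, binds boron and delivers hydride to the same face of C1, so the new C1–OH is trans to C3–OH. The aqueous acetic acid then hydrolyses the acetal at C8 while the triethylsilyl ethers remain.

Step 13
Reactants: 18 cis-fused octalin triol
Product: 19 (4Z,9Z)-1-hydroxy-4,10-dimethyl-6-(triethylsilyloxy)-7-[3-(triethylsilyloxy)prop-1-en-2-yl]cyclodeca-4,9-diene-3,8-dione (biogenetic locants)
Conditions: Pb(OAc)4, CH2Cl2, −20 °C; aq. NaHCO3 work-up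
Reagents that add atoms: none
Why: Criegee glycol cleavage: the two ring-fusion hydroxyls exchange acetate on tetravalent lead to give a five-membered cyclic plumbate ester, which fragments in a concerted two-electron step that breaks C3–C8, forms the C3 and C8 carbonyls and releases divalent lead as Pb(OAc)2. The closest known reaction is the cleavage of decalin-4a,8a-diols to cyclodecane-1,6-diones. The ten-membered ring is not closed by an exo or endo cyclisation but unveiled by cleaving the bond shared by the two six-membered rings (ring expansion by fragmentation). No stereocentre is created; C1, C6 and C7 are carried over from the rigid bicycle. Both olefins were endocyclic in six-membered rings and are therefore Z in 19. The step needs chemoselectivity for the vicinal diol over the secondary C1 alcohol, secured by the cis (gauche) glycol fixed in step 10, which reacts far faster at −20 °C than an isolated alcohol. It also needs the C7 centre to survive α to the new C8 ketone (β,γ-unsaturated, β-silyloxy), which the non-basic medium and short reaction time provide.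

Step 14
Reactants: 19 hydroxy dienedione
Product: 20 (4Z,9Z)-1,3-dihydroxy-8-ketone: 19 with C3 reduced to the carbinol anti to C1–OH (target configuration at C1 and C3)
Conditions: Me4NBH(OAc)3, MeCN/AcOH, −30 °C
Reagents that add atoms: none
Why: Evans–Saksena anti-reduction: the C1 alkoxy-boron hydride delivers hydride to the β-carbonyl C3 through a six-membered chair transition state, giving the 1,3-anti diol. Triacetoxyborohydride does not reduce a ketone without a nearby hydroxyl, so the C8 enone is spared.

Step 15
Reactants: 20 anti diol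
Product: 21 1,3-bis(tert-butyldimethylsilyl) ether of 20
Conditions: TBSOTf, 2,6-lutidine, CH2Cl2, −78 °C
Reagents that add atoms: tert-butyldimethylsilyl triflate, CC(C)(C)[Si](C)(C)OS(=O)(=O)C(F)(F)F
Why: Silylation of two secondary allylic alcohols at −78 °C with a hindered weak base, which does not enolise the C8 ketone; the tert-butyldimethylsilyl ethers outlast the later removal of the triethylsilyl groups.

Step 16
Reactants: 21 protected dienone
Product: 22 C8 allylic alcohol: C8–OH cis to the C7 side chain and the C6 silyloxy group (target configuration)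
Conditions: NaBH4, CeCl3·7H2O, MeOH, −78 °C
Reagents that add atoms: none
Why: Luche 1,2-reduction of the enone; hydride is expected to enter from the ring periphery anti to the bulky C7 side chain, giving the all-cis C6/C7/C8 triad. The low temperature and near-neutral medium avoid β-elimination of the C6 silyloxy group.

Step 17
Reactants: 22 C8 alcohol; 23 angelic acid
Product: 25 C8 angelate [(Z)-2-methylbut-2-enoate] of 22, via angelic 2,4,6-trichlorobenzoic anhydride 24 (not isolated)
Conditions: 23, 2,4,6-Cl3C6H2COCl, Et3N, toluene, rt; then 22, 75 °C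
Reagents that add atoms: none
Why: Yamaguchi-type acylation through the mixed anhydride without a nucleophilic catalyst, the established way to esterify hindered alcohols with angelic acid without Z→E isomerisation to the tiglate.

Step 18
Reactants: 25 angelate
Product: 26 6,12-diol: 25 with both triethylsilyl groups removed
Conditions: HF·pyridine, pyridine, THF, 0 °C
Reagents that add atoms: none
Why: Buffered fluoride cleaves the primary and secondary triethylsilyl ethers much faster than the secondary tert-butyldimethylsilyl ethers; the buffered medium suppresses acyl migration from O8 to O6.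

Step 19
Reactants: 26 6,12-diol
Product: 29 1,3-bis(tert-butyldimethylsilyl) ether of the target, via hydroxy enal 27 (not isolated), via lactol 28 (not isolated)
Conditions: TEMPO (cat.), PhI(OAc)2, CH2Cl2, rt
Reagents that add atoms: none
Why: Oxoammonium oxidation selects the primary allylic alcohol; the enal is captured by the cis C6 hydroxyl as a five-membered lactol, which is oxidised further to the α-methylene-γ-butyrolactone (oxidative lactonisation of a 2-methylene-1,4-diol). The cis fusion is preset by C6 and C7.

Step 20
Reactants: 29 bis-silyl ether of the target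
Product: 30 target (1S,3S,6S,7S,8R; 4Z,9Z)
Conditions: HF·pyridine, THF, 0 °C → rt
Reagents that add atoms: none
Why: Fluoride-mediated cleavage of the two secondary silyl ethers under mildly acidic, non-nucleophilic conditions that leave the methylene lactone, the angelate and the allylic alcohols intact.

## Compound list

1 | (S)-carvone, (5S)-2-methyl-5-(prop-1-en-2-yl)cyclohex-2-en-1-one | CC1=CC[C@@H](CC1=O)C(C)=C | starting material
2 | extended trimethylsilyl dienol ether of carvone (1-silyloxy-2-methylcyclohexa-1,3-diene, C7 as in 1) | C=C(C)[C@H]1C=CC(C)=C(O[Si](C)(C)C)C1 | intermediate (not isolated)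
3 | trans-γ-hydroxycarvone, (4R,5S)-4-hydroxy-2-methyl-5-(prop-1-en-2-yl)cyclohex-2-en-1-one | C=C(C)[C@H]1[C@H](O)C=C(C)C(=O)C1 | intermediate
4 | (1S,6S)-3-methyl-4-oxo-6-(prop-1-en-2-yl)cyclohex-2-en-1-yl 4-nitrobenzoate (cis) | C=C(C)[C@H]1[C@@H](OC(=O)c2ccc(cc2)[N+](=O)[O-])C=C(C)C(=O)C1 | intermediate
5 | (1S,6S)-6-(3-chloroprop-1-en-2-yl)-3-methyl-4-oxocyclohex-2-en-1-yl 4-nitrobenzoate | C=C(CCl)[C@H]1[C@@H](OC(=O)c2ccc(cc2)[N+](=O)[O-])C=C(C)C(=O)C1 | intermediate
6 | (1S,6S)-6-(3-acetoxyprop-1-en-2-yl)-3-methyl-4-oxocyclohex-2-en-1-yl 4-nitrobenzoate | C=C(COC(C)=O)[C@H]1[C@@H](OC(=O)c2ccc(cc2)[N+](=O)[O-])C=C(C)C(=O)C1 | intermediate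
7 | (4S,5S)-4-hydroxy-5-(3-hydroxyprop-1-en-2-yl)-2-methylcyclohex-2-en-1-one | C=C(CO)[C@H]1[C@@H](O)C=C(C)C(=O)C1 | intermediate
8 | (4S,5S)-2-methyl-4-(triethylsilyloxy)-5-[3-(triethylsilyloxy)prop-1-en-2-yl]cyclohex-2-en-1-one | C=C(CO[Si](CC)(CC)CC)[C@H]1[C@@H](O[Si](CC)(CC)CC)C=C(C)C(=O)C1 | intermediate
9 | α′-hydroxy ketone: 8 with OH at C8, trans to the C7 side chain | C=C(CO[Si](CC)(CC)CC)[C@H]1[C@@H](O[Si](CC)(CC)CC)C=C(C)C(=O)[C@@H]1O | intermediate
10 | 2-methoxypropan-2-yl ether of 9 | C=C(CO[Si](CC)(CC)CC)[C@H]1[C@@H](O[Si](CC)(CC)CC)C=C(C)C(=O)[C@@H]1OC(C)(C)OC | intermediate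
11 | 3-methylbut-3-en-2-one | CC(=O)C(C)=C | starting material
12 | lithium enolate of the Michael adduct of 10 and 11 | C=C(CO[Si](CC)(CC)CC)[C@H]1[C@@H](O[Si](CC)(CC)CC)C=C(C)C(=O)[C@]1(OC(C)(C)OC)CC(C)=C(C)[O-].[Li+] | intermediate (not isolated)
13 | C8-quaternary 1,5-diketone with C10 phenylselanyl group (C10 epimers) | C=C(CO[Si](CC)(CC)CC)[C@H]1[C@@H](O[Si](CC)(CC)CC)C=C(C)C(=O)[C@]1(OC(C)(C)OC)CC(C)([Se]c2ccccc2)C(C)=O | intermediate
14 | cis-fused bicyclic seleno ketol (C3–OH, C1 ketone, C8 acetal) | C=C(CO[Si](CC)(CC)CC)[C@H]1[C@@H](O[Si](CC)(CC)CC)C=C(C)[C@]2(O)CC(=O)C(C)([Se]c3ccccc3)C[C@]12OC(C)(C)OC | intermediate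
15 | selenoxide of 14 | C=C(CO[Si](CC)(CC)CC)[C@H]1[C@@H](O[Si](CC)(CC)CC)C=C(C)[C@]2(O)CC(=O)C(C)([Se](=O)c3ccccc3)C[C@]12OC(C)(C)OC | intermediate (not isolated)
16 | cis-fused octalenone (C9=C10–C1=O, C3–OH, C8 acetal) | C=C(CO[Si](CC)(CC)CC)[C@H]1[C@@H](O[Si](CC)(CC)CC)C=C(C)[C@]2(O)CC(=O)C(C)=C[C@]12OC(C)(C)OC | intermediate
17 | C8 2-methoxypropan-2-yl ether of triol 18 | C=C(CO[Si](CC)(CC)CC)[C@H]1[C@@H](O[Si](CC)(CC)CC)C=C(C)[C@]2(O)C[C@H](O)C(C)=C[C@]12OC(C)(C)OC | intermediate (not isolated)
18 | cis-fused octalin-1,3,8-triol (key-step precursor) | C=C(CO[Si](CC)(CC)CC)[C@H]1[C@@H](O[Si](CC)(CC)CC)C=C(C)[C@]2(O)C[C@H](O)C(C)=C[C@]12O | intermediate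
19 | (4Z,9Z)-1-hydroxy-4,10-dimethyl-6-(triethylsilyloxy)-7-[3-(triethylsilyloxy)prop-1-en-2-yl]cyclodeca-4,9-diene-3,8-dione (key-step product) | C=C(CO[Si](CC)(CC)CC)[C@H]1[C@@H](O[Si](CC)(CC)CC)/C=C(/C)C(=O)C[C@H](O)/C(C)=C\C1=O | intermediate
20 | 1,3-anti diol 8-ketone | C=C(CO[Si](CC)(CC)CC)[C@H]1[C@@H](O[Si](CC)(CC)CC)/C=C(/C)[C@@H](O)C[C@H](O)/C(C)=C\C1=O | intermediate
21 | 1,3-bis(tert-butyldimethylsilyl) ether of 20 | C=C(CO[Si](CC)(CC)CC)[C@H]1[C@@H](O[Si](CC)(CC)CC)/C=C(/C)[C@@H](O[Si](C)(C)C(C)(C)C)C[C@H](O[Si](C)(C)C(C)(C)C)/C(C)=C\C1=O | intermediate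
22 | C8 allylic alcohol (OH cis to the C7 side chain) | C=C(CO[Si](CC)(CC)CC)[C@H]1[C@@H](O[Si](CC)(CC)CC)/C=C(/C)[C@@H](O[Si](C)(C)C(C)(C)C)C[C@H](O[Si](C)(C)C(C)(C)C)/C(C)=C\[C@H]1O | intermediate
23 | angelic acid, (Z)-2-methylbut-2-enoic acid | C/C=C(/C)C(=O)O | starting material
24 | angelic 2,4,6-trichlorobenzoic anhydride | C/C=C(/C)C(=O)OC(=O)c1c(Cl)cc(Cl)cc1Cl | intermediate (not isolated)
25 | C8 angelate of 22 | C=C(CO[Si](CC)(CC)CC)[C@H]1[C@@H](O[Si](CC)(CC)CC)/C=C(/C)[C@@H](O[Si](C)(C)C(C)(C)C)C[C@H](O[Si](C)(C)C(C)(C)C)/C(C)=C\[C@H]1OC(=O)/C(C)=C\C | intermediate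
26 | 6,12-diol (both triethylsilyl groups removed) | C=C(CO)[C@H]1[C@@H](O)/C=C(/C)[C@@H](O[Si](C)(C)C(C)(C)C)C[C@H](O[Si](C)(C)C(C)(C)C)/C(C)=C\[C@H]1OC(=O)/C(C)=C\C | intermediate
27 | C12 aldehyde (hydroxy enal) from 26 | C=C(C=O)[C@H]1[C@@H](O)/C=C(/C)[C@@H](O[Si](C)(C)C(C)(C)C)C[C@H](O[Si](C)(C)C(C)(C)C)/C(C)=C\[C@H]1OC(=O)/C(C)=C\C | intermediate (not isolated)
28 | lactol (C12 hemiacetal, epimers) | C=C1C(O)O[C@H]2/C=C(/C)[C@@H](O[Si](C)(C)C(C)(C)C)C[C@H](O[Si](C)(C)C(C)(C)C)/C(C)=C\[C@@H](OC(=O)/C(C)=C\C)[C@@H]12 | intermediate (not isolated)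
29 | 1,3-bis(tert-butyldimethylsilyl) ether of the target | C=C1C(=O)O[C@H]2/C=C(/C)[C@@H](O[Si](C)(C)C(C)(C)C)C[C@H](O[Si](C)(C)C(C)(C)C)/C(C)=C\[C@@H](OC(=O)/C(C)=C\C)[C@@H]12 | intermediate
30 | CNP0152559.4, (1S,3S,6S,7S,8R; 4Z,9Z) 1,3-dihydroxy-8-angeloyloxy germacra-4,9,11(13)-trien-12,6-olide (biogenetic locants) | C=C1C(=O)O[C@H]2/C=C(/C)[C@@H](O)C[C@H](O)/C(C)=C\[C@@H](OC(=O)/C(C)=C\C)[C@@H]12 | target

## Step count and risk

Total step count: 20. Longest linear sequence: 20 steps from 1 (11 and 23 are purchased).

**Step 13 (key step).** The cleavage itself is expected to be fast. The likely trouble lies in what the free C1 hydroxyl of 19 does afterwards: transannular addition to the C8 carbonyl across the Z C9=C10 bond (a five-membered hemiketal), or loss of water or retro-aldol cleavage of the β-hydroxy ketone. Enolisation of the C8 ketone towards C7 is the second danger, leading to epimerisation, conjugation of the C11=C13 olefin or loss of the C6 silyloxy group. The fallback removes the free hydroxyl and changes the control element at C3. From 18 the secondary C1 alcohol alone is silylated (TBSCl, imidazole) to give the C1 silyl ether of the octalin diol F1. Pb(OAc)4 then gives the hydroxyl-free dienedione F2. The less hindered C3 enone of F2 (C8 is flanked by the branched C7) is reduced under reagent control with (R)-2-methyl-CBS-oxazaborolidine and catecholborane to the C3 alcohol F3. Silylation of F3 with TBSOTf and 2,6-lutidine rejoins the route at 21, bypassing 19 and 20.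

**Step 9.** The crowded tertiary α-alkoxy enolate may transfer a proton to the vinyl ketone, or the adduct enolate may start oligomerising 11, in place of clean 1,4-addition. The fallback builds ring A by metathesis from 10:
- Allylation (LiN(i-Pr)2; allyl bromide, anti to the C7 side chain) gives the C8-allyl ketone F4.
- Isomerisation with RuHCl(CO)(PPh3)3 in toluene gives the C8-propenyl ketone F5.
- Addition of the lithium enolate of N-methoxy-N-methylacetamide to the C3 carbonyl, anti to the axial C8 oxygen, gives the β-hydroxy Weinreb amide F6.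
- Isopropenylmagnesium bromide gives the β-hydroxy dienone F7.
- Ring-closing metathesis with the second-generation Grubbs catalyst returns to 16.

This detour is two steps longer, and its C3 configuration rests on a Felkin-type argument instead of on a tether.

**Step 11.** Syn-elimination of the selenoxide can run towards the C10 methyl group (exocyclic methylene ketone) instead of into the ring, and benzeneselenenic acid can add to the other olefins. The fallback avoids selenium altogether. From 10 the Michael addition is quenched with acid, without the selenium trap, to give the selenium-free 1,5-diketone F8. The same aldol closure gives the saturated cis-fused ketol F9. Dehydrogenation of F9 with the complex of IBX and 4-methoxypyridine N-oxide in DMSO at room temperature returns to 16; only the C9=C10 enone can form because C3 bears no hydrogen.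

**Step 16.** Facial selectivity of hydride addition to a ketone in a flexible ten-membered ring is the least predictable element of the route; attack from the wrong face gives the C8 epimer. The fallback uses that epimer: the 8-epi alcohol F10 is esterified with 23 under Mitsunobu conditions (PPh3, DIAD, toluene), which inverts C8 and installs the angelate in one operation, rejoining the route at 25.

## Further compounds

F1 | step 13 | C1 tert-butyldimethylsilyl ether of octalin triol 18 | C=C(CO[Si](CC)(CC)CC)[C@H]1[C@@H](O[Si](CC)(CC)CC)C=C(C)[C@]2(O)C[C@H](O[Si](C)(C)C(C)(C)C)C(C)=C[C@]12O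
F2 | step 13 | C1 tert-butyldimethylsilyl ether of dienedione 19 | C=C(CO[Si](CC)(CC)CC)[C@H]1[C@@H](O[Si](CC)(CC)CC)/C=C(/C)C(=O)C[C@H](O[Si](C)(C)C(C)(C)C)/C(C)=C\C1=O
F3 | step 13 | C3 alcohol from F2 (C1 mono-silyl ether of 20) | C=C(CO[Si](CC)(CC)CC)[C@H]1[C@@H](O[Si](CC)(CC)CC)/C=C(/C)[C@@H](O)C[C@H](O[Si](C)(C)C(C)(C)C)/C(C)=C\C1=O
F4 | step 9 | C8-allyl derivative of 10 (allyl trans to the C7 side chain) | C=C(CO[Si](CC)(CC)CC)[C@H]1[C@@H](O[Si](CC)(CC)CC)C=C(C)C(=O)[C@]1(OC(C)(C)OC)CC=C
F5 | step 9 | C8-(E)-prop-1-enyl isomer of F4 | C=C(CO[Si](CC)(CC)CC)[C@H]1[C@@H](O[Si](CC)(CC)CC)C=C(C)C(=O)[C@]1(OC(C)(C)OC)/C=C/C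
F6 | step 9 | C3 tertiary alcohol bearing CH2C(=O)N(OMe)Me, from F5 | C=C(CO[Si](CC)(CC)CC)[C@H]1[C@@H](O[Si](CC)(CC)CC)C=C(C)[C@](O)(CC(=O)N(C)OC)[C@]1(OC(C)(C)OC)/C=C/C
F7 | step 9 | β-hydroxy isopropenyl ketone from F6 (metathesis substrate) | C=C(CO[Si](CC)(CC)CC)[C@H]1[C@@H](O[Si](CC)(CC)CC)C=C(C)[C@](O)(CC(=O)C(C)=C)[C@]1(OC(C)(C)OC)/C=C/C
F8 | step 11 | selenium-free 1,5-diketone from 10 and 11 | C=C(CO[Si](CC)(CC)CC)[C@H]1[C@@H](O[Si](CC)(CC)CC)C=C(C)C(=O)[C@]1(OC(C)(C)OC)CC(C)C(C)=O
F9 | step 11 | saturated cis-fused ketol from F8 | C=C(CO[Si](CC)(CC)CC)[C@H]1[C@@H](O[Si](CC)(CC)CC)C=C(C)[C@]2(O)CC(=O)C(C)C[C@]12OC(C)(C)OC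
F10 | step 16 | C8 epimer of alcohol 22 | C=C(CO[Si](CC)(CC)CC)[C@H]1[C@@H](O[Si](CC)(CC)CC)/C=C(/C)[C@@H](O[Si](C)(C)C(C)(C)C)C[C@H](O[Si](C)(C)C(C)(C)C)/C(C)=C\[C@@H]1O
A1 | alternative 1 | isoxazoline-bridged ten-membered ring with cis-lactone | C1C(=O)O[C@H]2/C=C(/C)[C@@H]3CC(=NO3)/C(C)=C\[C@@H](O[Si](C)(C)C(C)(C)C)[C@@H]12
A2 | alternative 1 | open-chain aldoxime with terminal diene (precursor of A1) | ON=C/C(C)=C\[C@@H](O[Si](C)(C)C(C)(C)C)[C@H]1CC(=O)O[C@H]1/C=C(/C)C=C
A3 | alternative 2 | (4Z,9Z)-cyclodecadien-6-one with C7 acetate arm | COC(=O)C[C@H]1C(=O)/C=C(/C)[C@@H](O[Si](C)(C)C(C)(C)C)C[C@H](O[Si](C)(C)C(C)(C)C)/C(C)=C\[C@H]1OCc2ccc(OC)cc2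
A4 | alternative 2 | seco S-ethyl thioester with (Z)-alkenyl tributylstannane (precursor of A3) | CCSC(=O)[C@H](CC(=O)OC)[C@H](OCc1ccc(OC)cc1)/C=C(C)\[C@@H](O[Si](C)(C)C(C)(C)C)C[C@H](O[Si](C)(C)C(C)(C)C)/C(C)=C\[Sn](CCCC)(CCCC)CCCC
A5 | alternative 3 | target as its C1 tert-butyldimethylsilyl ether | C=C1C(=O)O[C@H]2/C=C(/C)[C@@H](O)C[C@H](O[Si](C)(C)C(C)(C)C)/C(C)=C\[C@@H](OC(=O)/C(C)=C\C)[C@@H]12
A6 | alternative 3 | seco C3 aldehyde with (Z)-C4 alkenyl iodide (precursor of A5) | C=C1C(=O)O[C@@H](/C=C(C)\I)[C@H]1[C@H](OC(=O)/C(C)=C\C)/C=C(C)\[C@@H](O[Si](C)(C)C(C)(C)C)CC=O
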